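## The problem

Target 20, 2-[3-chloro-4-hydroxy-2-methoxy-6-(methoxycarbonyl)phenoxy]-6-hydroxy-4-methylbenzoic acid, is a diaryl ether with no stereocentre, so the difficulty lies wholly in regiochemistry and chemoselectivity. Ring A is pentasubstituted (C1 CO2Me, C2 H, C3 OH, C4 Cl, C5 OMe, C6 ether oxygen). Ring B is an orsellinic acid unit (C1 CO2H, C2 ether oxygen, C3 H, C4 CH3, C5 H, C6 OH). The ether oxygen sits between OMe and CO2Me on ring A and next to the carboxyl carbon on ring B, so the rings must be joined at crowded positions where copper-mediated and addition–elimination etherifications are at their limit. The two carboxyl groups must end in different states, methyl ester on ring A and free acid on ring B, which excludes any late saponification or unselective esterification. Several groups are fragile: the 2,6-dioxygenated benzoic acid loses CO2 in hot acid, the aryl chloride is at risk under hydrogenolysis, the ring A methyl ether must survive the unmasking of two phenols, and an ester ortho to the ether oxygen invites xanthone closure whenever a carbanion appears on the other ring. The enabling feature is the contiguous array C2 (ether O), C1 (CO2H), C6 (OH) of ring B: an oxygen nucleophile and then a carbon electrophile adding across a 3-oxygenated aryne give exactly this pattern, with the C4 methyl group as a bystander.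

## Retrosynthesis

**20 to 19.** The two O–benzyl bonds are cut last, leading back to bis(benzyl ether) 19. Benzyl is preferred to methyl or acetal protection because both ethers fall in one Lewis-acid operation with a cation scavenger, which spares the aryl chloride (unlike hydrogenolysis), the methyl ester and the ring A methyl ether. The forward step must discriminate benzyl from methyl ether.

**19 to 18.** The ring A C1–CO2Me bond is cut, giving aryl bromide 18. An ester at this position during ring B construction would offer an acyl group to any carbanion next to the ether oxygen, whereas a bromide is inert there. Methoxycarbonylation then writes the methyl ester onto ring A while the ring B acid stays free, so the two carboxyl groups are differentiated by order of events. The forward step needs palladium insertion into a hindered C–Br bond in preference to C–Cl, with a carboxylate present.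

**18 to 7, 15 and 16.** The ring B C2–O ether bond and the C1–CO2H bond are cut together. This leads to phenol 7, silyl triflate 15 (the source of aryne 17) and carbon dioxide 16. A conventional etherification would have to join two doubly ortho-substituted partners. Making the ether first and carboxylating afterwards would require a lithiation that the ring A bromide cannot survive. The three-component cut is convergent and reduces 18 to two aromatic pieces of similar size. It asks that the phenoxide add only to the aryne carbon remote from the benzyloxy group and that the resulting anion meet 16 before a proton.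

**7 to 1.** Phenol 7 is traced through benzyl ether 6, phenol 5, formate 4, aldehyde 3 and bromophenol 2 to aldehyde 1. Compound 1 already carries Cl, OMe and OH in the required contiguous order. Its formyl group is a latent oxygen (Baeyer–Villiger), its free phenol directs bromine to the carbon that will later bear the ester, and a temporary acetal keeps the two oxygens distinguishable. Only functional-group changes on an intact ring are required.

**15 to 8.** Silyl triflate 15 is traced through silyl phenol 14, silyl carbamate 13 (formed through the N-silylated species 11 and 12), carbamate 10 and monobenzyl ether 9 to orcinol 8. The silicon is placed by directed metalation at the carbon between the two oxygens, the only position activated by both. The sequence must desymmetrise 8 and metalate without disturbing the benzyl ether.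

## Roads not taken

**Alternative 1:** The cut runs through C1–C2 and C1–C6 of ring A, so ring A is folded last from an open chain attached to the ring B oxygen.
- Forward step: the methyl ketone enolate of enone A1 is acylated by dimethyl oxalate A2 (C2–C1). The carbon bearing the aryloxy group then condenses with the new keto group (C6–C1), and dehydration with enolisation gives phenol A3.
- Merits: no aryl–O–aryl bond is made between two aromatic rings, since the ring B oxygen is alkylated at an sp3 carbon. The carboxyl groups are distinguished as tert-butyl and methyl esters, and A3 needs one acid treatment to reach 20.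
- Weak points: A1 is a tetrasubstituted chloro(methoxy)enone whose Z geometry must be secured, and as a vinylogous ester it is open to addition–elimination by alkoxides and enolates. Deprotonation must occur at the methyl group and then at the aryloxymethylene carbon in that order. Acylpyruvate intermediates tend to close through oxygen to pyranones or furanones instead of through carbon.
- Comparison: this road has the better endgame, with no palladium step and one deprotection, and its key step rests on known condensation chemistry. The chosen plan sets against it that 1 supplies the Cl/OMe/OH array ready-made, that 7 and 15 are stable aromatic partners, and that the aryne fixes the regiochemistry.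

**Alternative 2:** The cut runs through C4–C5 and C1–C2 of ring B, building ring B on a complete ring A.
- Forward step: the dianion of benzyl acetoacetate A5 adds through its terminal carbon to the ketone of enone A4 (C5–C4). A Lewis acid ionises the tertiary alcohol, the central carbon closes on the carbon bearing chlorine and the aryloxy group (C1–C2), and dehydration with loss of chloride gives A6.
- Merits: ring A enters with its methyl ester in place, so no carbonylation is needed. The benzyl ester and benzyl ether fall together, and dianion benzannulations to salicylates are established.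
- Weak points: A4 is a vinylogous acid chloride, so the dianion may attack the chlorinated carbon or the ring A ester instead of the ketone. Making A4 requires a single substitution on a dichloroenone by the same hindered ring A phenol. In the ring closure, loss of the aryloxy group instead of chloride would destroy the ether.
- Comparison: this road is better in avoiding the bromide-to-ester step. The chosen plan uses the same hindered phenoxide but on an aryne, where crowding matters least and no leaving-group choice can erase the ether.

**Alternative 3:** The cut runs through C2–C3 and C1–C6 of ring B.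
- Forward step: a Diels–Alder reaction of diene A7 with aryloxypropiolate A8, followed by loss of the methoxy and silyl groups from the adduct, gives salicylate A9.
- Merits: the regiochemistry of vinylketene acetal cycloadditions to alkynoates is dependable. The neutral thermal conditions tolerate the ring A ester, and A9 emerges with the C6 hydroxyl already free.
- Weak points: A8 is an aryl alkynyl ether conjugated to an ester. It must be made from the hindered ring A phenol and is prone to hydration and nucleophilic addition. The aryloxy donor lowers the electrophilicity of the alkyne carbon that must bond to the diene terminus, so forcing conditions may be needed with a moisture-sensitive diene.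
- Comparison: this is the strongest competitor, because its key step is an established reaction type and the chosen key step is not. The chosen plan offers bench-stable partners 7 and 15, no sensitive alkynyl ether, and CO2 as the one-carbon source.

Key step: step 10

Assumption: 2-chloro-4-hydroxy-3-methoxybenzaldehyde (1) and orcinol (8) are taken as catalogue compounds; ring A is the chlorinated ring and ring B the methyl-bearing ring, with the locants used above.

## Route

**Step 1**
Reactants: 1 2-chloro-4-hydroxy-3-methoxybenzaldehyde
Product: 2 5-bromo-2-chloro-4-hydroxy-3-methoxybenzaldehyde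
Conditions: Br2, AcOH, rt
Reagents that add atoms: bromine, BrBr
Why: Electrophilic aromatic bromination; the free phenol directs to its only open ortho position (C5), while C6 is ortho to the deactivating formyl group and served only by the twisted, weaker methoxy donor.

**Step 2**
Reactants: 2 5-bromo-2-chloro-4-hydroxy-3-methoxybenzaldehyde
Product: 3 5-bromo-2-chloro-3-methoxy-4-(methoxymethoxy)benzaldehyde
Conditions: MOMCl, i-Pr2NEt, CH2Cl2, 0 °C to rt
Reagents that add atoms: chloromethyl methyl ether, COCCl
Why: Williamson-type O-alkylation of the acidic phenol (MOM protection); the acetal masks this oxygen so that the oxygen created in step 3 can be distinguished from it.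

**Step 3**
Reactants: 3 5-bromo-2-chloro-3-methoxy-4-(methoxymethoxy)benzaldehyde
Product: 5 5-bromo-2-chloro-3-methoxy-4-(methoxymethoxy)phenol, via 5-bromo-2-chloro-3-methoxy-4-(methoxymethoxy)phenyl formate 4 (not isolated)
Conditions: mCPBA, CH2Cl2, 0 °C to rt; then K2CO3 (cat.), MeOH, rt
Reagents that add atoms: 3-chloroperbenzoic acid (mCPBA), OOC(=O)c1cccc(Cl)c1
Why: Baeyer–Villiger oxidation of the benzaldehyde; the aryl group, with its para alkoxy donor, migrates to give formate 4, which mild methanolysis cleaves to the phenol without touching the MOM acetal.

**Step 4**
Reactants: 5 5-bromo-2-chloro-3-methoxy-4-(methoxymethoxy)phenol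
Product: 6 1-(benzyloxy)-5-bromo-2-chloro-3-methoxy-4-(methoxymethoxy)benzene
Conditions: BnBr, K2CO3, DMF, rt
Reagents that add atoms: benzyl bromide, BrCc1ccccc1
Why: Williamson ether synthesis on the new phenol; benzyl is chosen so that it leaves together with the ring B benzyl ether in the final step.

**Step 5**
Reactants: 6 1-(benzyloxy)-5-bromo-2-chloro-3-methoxy-4-(methoxymethoxy)benzene
Product: 7 4-(benzyloxy)-6-bromo-3-chloro-2-methoxyphenol
Conditions: HCl (conc., cat.), MeOH, 50 °C
Reagents that add atoms: none
Why: Acid-catalysed acetal exchange removes the MOM group while the aryl benzyl ether and both halides are inert; this frees the hindered phenol that serves as the nucleophile in step 10.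

**Step 6**
Reactants: 8 orcinol (5-methylbenzene-1,3-diol)
Product: 9 3-(benzyloxy)-5-methylphenol
Conditions: BnBr (substoichiometric), K2CO3, DMF, rt
Reagents that add atoms: benzyl bromide, BrCc1ccccc1
Why: Williamson monoalkylation of a symmetrical diol run with the diol in excess; the outcome is statistical, but unreacted 8 and the dibenzyl ether separate easily and 8 is recycled.

**Step 7**
Reactants: 9 3-(benzyloxy)-5-methylphenol
Product: 10 3-(benzyloxy)-5-methylphenyl N-isopropylcarbamate
Conditions: i-PrNCO, Et3N (cat.), CH2Cl2, rt
Reagents that add atoms: isopropyl isocyanate, CC(C)N=C=O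
Why: Base-catalysed addition of the phenol to the isocyanate gives the secondary carbamate, a directing group for ortho-metalation that can later be removed without hydrolysis.

**Step 8**
Reactants: 10 3-(benzyloxy)-5-methylphenyl N-isopropylcarbamate
Product: 13 3-(benzyloxy)-5-methyl-2-(trimethylsilyl)phenyl N-isopropylcarbamate, via 3-(benzyloxy)-5-methylphenyl N-(tert-butyldimethylsilyl)-N-isopropylcarbamate 11 (not isolated), via 3-(benzyloxy)-5-methyl-2-(trimethylsilyl)phenyl N-(tert-butyldimethylsilyl)-N-isopropylcarbamate 12 (not isolated)
Conditions: TBSOTf, TMEDA, Et2O, 0 °C to rt; n-BuLi, TMEDA, −78 °C; TMSCl, −78 °C to rt; aq. NaHSO4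
Reagents that add atoms: chlorotrimethylsilane, C[Si](C)(C)Cl
Why: Directed ortho-metalation; after N-silylation in the flask (11), n-BuLi/TMEDA lithiates C2, the one position activated by both the carbamate and the benzyloxy oxygen, and TMSCl traps the aryllithium (12). The N-silyl group is lost on acidic work-up.

**Step 9**
Reactants: 13 3-(benzyloxy)-5-methyl-2-(trimethylsilyl)phenyl N-isopropylcarbamate
Product: 15 3-(benzyloxy)-5-methyl-2-(trimethylsilyl)phenyl trifluoromethanesulfonate, via 3-(benzyloxy)-5-methyl-2-(trimethylsilyl)phenol 14 (not isolated)
Conditions: DBU, Et2NH, MeCN, 40 °C; then PhNTf2, rt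
Reagents that add atoms: N-phenylbis(trifluoromethanesulfonimide), O=S(=O)(N(c1ccccc1)S(=O)(=O)C(F)(F)F)C(F)(F)F
Why: DBU deprotonates the N–H carbamate, which fragments (E1cB) to the phenoxide of 14 and an isocyanate that Et2NH scavenges as a urea; the phenoxide is sulfonylated in the same flask, a known one-flask entry to 2-silylaryl triflates.

**Step 10**
Reactants: 7 4-(benzyloxy)-6-bromo-3-chloro-2-methoxyphenol; 15 3-(benzyloxy)-5-methyl-2-(trimethylsilyl)phenyl trifluoromethanesulfonate; 16 carbon dioxide
Product: 18 2-(benzyloxy)-6-[4-(benzyloxy)-6-bromo-3-chloro-2-methoxyphenoxy]-4-methylbenzoic acid, via 3-(benzyloxy)-5-methylbenzyne 17 (not isolated)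
Conditions: 7, NaH, THF, 0 °C; then CsF, 18-crown-6, CO2 (2 bar), slow addition of 15, THF, 0 °C to rt; then aq. HCl
Reagents that add atoms: none
Why: Proposed new method: fluoride attacks the silicon of 15 and triflate leaves to give aryne 17, whose triple bond is distorted by the adjacent benzyloxy group so that the phenoxide of 7 attacks the carbon meta to that oxygen and the negative charge develops on the carbon ortho to it, where the C–O sigma bond stabilises it inductively. The aryl anion, flanked by the new aryloxy group and the benzyloxy group, is then captured by CO2 (16) to give the carboxylate and, after acidification, acid 18, so the C2–O and C1–CO2H bonds of ring B form in one operation. The closest known reaction types are the coupling of arynes, amines and CO2 to anthranilic acid derivatives and the regioselective addition of phenoxides to 3-alkoxyarynes with protonation of the anion; a phenoxide as nucleophile with CO2 as terminating electrophile has not been shown. No ring closes and no stereocentre is formed. Regioselectivity rests on the benzyloxy group of 17, the methyl group being too remote to compete. Capture by CO2 instead of a proton is secured by preforming the phenoxide with NaH and working in THF without acidic O–H or C–H donors. Ring A carries bromide in place of its ester, so the anion finds no acyl group for xanthone closure and cannot reach the linear geometry needed for bromine transfer within the six-membered array. Slow addition of 15 keeps the aryne concentration low, so the phenoxide, not fluoride or the product carboxylate, is the nucleophile that intercepts it.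

**Step 11**
Reactants: 18 2-(benzyloxy)-6-[4-(benzyloxy)-6-bromo-3-chloro-2-methoxyphenoxy]-4-methylbenzoic acid
Product: 19 2-(benzyloxy)-6-[4-(benzyloxy)-3-chloro-2-methoxy-6-(methoxycarbonyl)phenoxy]-4-methylbenzoic acid
Conditions: Pd(OAc)2 (cat.), Xantphos (cat.), CO (1 atm), Et3N, MeOH–toluene, 80 °C; then aq. HCl
Reagents that add atoms: carbon monoxide, [C-]#[O+]; methanol, CO
Why: Palladium-catalysed methoxycarbonylation of an aryl bromide; zerovalent palladium formed from Pd(OAc)2 and Xantphos inserts into C–Br in preference to the hindered, electron-rich C–Cl bond, CO insertion gives the acylpalladium species and methanolysis releases the ester. The ring B acid is present as its triethylammonium carboxylate and stays unesterified.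

**Step 12**
Reactants: 19 2-(benzyloxy)-6-[4-(benzyloxy)-3-chloro-2-methoxy-6-(methoxycarbonyl)phenoxy]-4-methylbenzoic acid
Product: 20 2-[3-chloro-4-hydroxy-2-methoxy-6-(methoxycarbonyl)phenoxy]-6-hydroxy-4-methylbenzoic acid
Conditions: BCl3, pentamethylbenzene, CH2Cl2, −78 °C; then MeOH
Reagents that add atoms: none
Why: Lewis-acid debenzylation with a cation scavenger; BCl3 activates the benzylic ether oxygens and pentamethylbenzene captures the benzyl cations, so both aryl benzyl ethers cleave at low temperature while the aryl chloride, the methyl ester and the non-chelated methyl ether remain.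

## Compound list

1 | 2-chloro-4-hydroxy-3-methoxybenzaldehyde (2-chlorovanillin) | O=Cc1ccc(O)c(OC)c1Cl | starting material
2 | 5-bromo-2-chloro-4-hydroxy-3-methoxybenzaldehyde | O=Cc1cc(Br)c(O)c(OC)c1Cl | intermediate
3 | 5-bromo-2-chloro-3-methoxy-4-(methoxymethoxy)benzaldehyde | O=Cc1cc(Br)c(OCOC)c(OC)c1Cl | intermediate
4 | 5-bromo-2-chloro-3-methoxy-4-(methoxymethoxy)phenyl formate | O=COc1cc(Br)c(OCOC)c(OC)c1Cl | intermediate
5 | 5-bromo-2-chloro-3-methoxy-4-(methoxymethoxy)phenol | Oc1cc(Br)c(OCOC)c(OC)c1Cl | intermediate
6 | 1-(benzyloxy)-5-bromo-2-chloro-3-methoxy-4-(methoxymethoxy)benzene | Clc1c(OCc2ccccc2)cc(Br)c(OCOC)c1OC | intermediate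
7 | 4-(benzyloxy)-6-bromo-3-chloro-2-methoxyphenol | Oc1c(Br)cc(OCc2ccccc2)c(Cl)c1OC | intermediate
8 | orcinol (5-methylbenzene-1,3-diol) | Cc1cc(O)cc(O)c1 | starting material
9 | 3-(benzyloxy)-5-methylphenol | Cc1cc(O)cc(OCc2ccccc2)c1 | intermediate
10 | 3-(benzyloxy)-5-methylphenyl N-isopropylcarbamate | CC(C)NC(=O)Oc1cc(C)cc(OCc2ccccc2)c1 | intermediate
11 | 3-(benzyloxy)-5-methylphenyl N-(tert-butyldimethylsilyl)-N-isopropylcarbamate | CC(C)N([Si](C)(C)C(C)(C)C)C(=O)Oc1cc(C)cc(OCc2ccccc2)c1 | intermediate
12 | 3-(benzyloxy)-5-methyl-2-(trimethylsilyl)phenyl N-(tert-butyldimethylsilyl)-N-isopropylcarbamate | CC(C)N([Si](C)(C)C(C)(C)C)C(=O)Oc1cc(C)cc(OCc2ccccc2)c1[Si](C)(C)C | intermediate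
13 | 3-(benzyloxy)-5-methyl-2-(trimethylsilyl)phenyl N-isopropylcarbamate | CC(C)NC(=O)Oc1cc(C)cc(OCc2ccccc2)c1[Si](C)(C)C | intermediate
14 | 3-(benzyloxy)-5-methyl-2-(trimethylsilyl)phenol | Cc1cc(O)c([Si](C)(C)C)c(OCc2ccccc2)c1 | intermediate
15 | 3-(benzyloxy)-5-methyl-2-(trimethylsilyl)phenyl trifluoromethanesulfonate | Cc1cc(OCc2ccccc2)c([Si](C)(C)C)c(OS(=O)(=O)C(F)(F)F)c1 | intermediate
16 | carbon dioxide | O=C=O | starting material
17 | 3-(benzyloxy)-5-methylbenzyne (3-benzyloxy-5-methyl-1,2-didehydrobenzene) | CC1=CC#CC(OCc2ccccc2)=C1 | intermediate
18 | 2-(benzyloxy)-6-[4-(benzyloxy)-6-bromo-3-chloro-2-methoxyphenoxy]-4-methylbenzoic acid | OC(=O)c1c(OCc2ccccc2)cc(C)cc1Oc1c(Br)cc(OCc2ccccc2)c(Cl)c1OC | intermediate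
19 | 2-(benzyloxy)-6-[4-(benzyloxy)-3-chloro-2-methoxy-6-(methoxycarbonyl)phenoxy]-4-methylbenzoic acid | COC(=O)c1cc(OCc2ccccc2)c(Cl)c(OC)c1Oc1cc(C)cc(OCc2ccccc2)c1C(=O)O | intermediate
20 | 2-[3-chloro-4-hydroxy-2-methoxy-6-(methoxycarbonyl)phenoxy]-6-hydroxy-4-methylbenzoic acid | COC(=O)c1cc(O)c(Cl)c(OC)c1Oc1cc(C)cc(O)c1C(=O)O | target

## Step count and least certain steps

Total steps: 12. Longest linear sequence: 8 steps (steps 1 to 5, then 10, 11 and 12); the ring B branch (steps 6 to 9) joins at step 10.

**Step 10 (key step).**
- Most likely failure: premature protonation of the aryl anion by adventitious proton donors before it meets CO2, which would stop at the simple ether. Addition of the wrong oxygen nucleophile to the aryne is also possible, namely the phenoxide–CO2 adduct (leading by acyl transfer to an ester instead of an ether) or the product carboxylate. Tying the phenoxide up as its carbonate under CO2 pressure could also slow the addition.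
- Fallback (leaves at 7, returns at 18; the aryne is abandoned for addition–elimination followed by oxidation): 3-fluoro-5-methylphenol F1 (purchased) is benzylated (BnBr, K2CO3) to 1-(benzyloxy)-3-fluoro-5-methylbenzene F2. Lithiation between fluorine and the benzyloxy group (n-BuLi, THF, −78 °C) and formylation with DMF give 2-(benzyloxy)-6-fluoro-4-methylbenzaldehyde F3. The phenoxide of 7 (K2CO3, DMF, 100 °C) displaces the fluoride ortho to the formyl group to give 2-(benzyloxy)-6-[4-(benzyloxy)-6-bromo-3-chloro-2-methoxyphenoxy]-4-methylbenzaldehyde F4. Pinnick oxidation (NaClO2, NaH2PO4, 2-methyl-2-butene) then gives 18.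

**Step 11.**
- Most likely failure: slow oxidative addition at the electron-rich bromide next to the bulky aryloxy group, so that reductive loss of bromine or sequestration of palladium by the carboxylate competes with carbonylation.
- Fallback (leaves at 18, returns at 19; organolithium carboxylation with steric differentiation instead of catalysis): 18 is converted to its carboxylate (NaH, THF), bromine–lithium exchange (n-BuLi, −78 °C) and quenching with CO2 give 5-(benzyloxy)-2-[3-(benzyloxy)-2-carboxy-5-methylphenoxy]-4-chloro-3-methoxybenzoic acid F5. Fischer esterification (HCl, MeOH, 40 °C) then esterifies only the ring A acid, because the ring B acid lies between two ortho substituents and resists acid-catalysed esterification.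

**Step 8.**
- Most likely failure: deprotonation at the benzylic CH2 of the benzyl ether (followed by Wittig rearrangement), or lithiation at C6 instead of C2, competing with the desired metalation.
- Fallback (leaves at 8, returns at 14 and then 15; the benzyl ether is introduced only after the metalation): 8 is converted with ClCONEt2 and NaH to 5-methyl-1,3-phenylene bis(N,N-diethylcarbamate) F6. Lithiation between the two carbamates (s-BuLi, TMEDA, THF, −78 °C) and silylation with TMSCl give 5-methyl-2-(trimethylsilyl)-1,3-phenylene bis(N,N-diethylcarbamate) F7. LiAlH4 removes both carbamates to give 5-methyl-2-(trimethylsilyl)benzene-1,3-diol F8. Monobenzylation (BnBr, K2CO3) gives 14, which is triflated with PhNTf2 to 15.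

**Step 6.**
- Most likely failure: over-alkylation, because the second hydroxyl is as reactive as the first, so material is lost to the dibenzyl ether.
- Fallback (leaves at 8, returns at 9; exhaustive alkylation followed by self-limiting dealkylation): 8 is fully benzylated (excess BnBr, K2CO3) to 1,3-bis(benzyloxy)-5-methylbenzene F9. NaSEt in DMF at 120 °C removes one benzyl group by substitution at the benzylic carbon; the phenoxide formed deactivates the second ether, so the reaction stops at 9.

**Step 12.**
- Most likely failure: incomplete cleavage of the second benzyl ether at low temperature or, on warming, attack of the Lewis acid on the ring A methyl ether and benzylation of the electron-rich ring B by escaped benzyl cations.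
- Fallback (leaves at 19, returns at 20; reductive instead of Lewis-acid cleavage): hydrogenolysis (H2, Pd/C, EtOAc, rt) stopped at uptake of two equivalents. The aryl chloride lies between two ortho substituents and should be reduced more slowly than the benzyl ethers. This fallback makes no new compound (F0).

## Further compounds

F1 | step 10 | 3-fluoro-5-methylphenol (purchased) | Cc1cc(O)cc(F)c1
F2 | step 10 | 1-(benzyloxy)-3-fluoro-5-methylbenzene | Cc1cc(F)cc(OCc2ccccc2)c1
F3 | step 10 | 2-(benzyloxy)-6-fluoro-4-methylbenzaldehyde | O=Cc1c(F)cc(C)cc1OCc1ccccc1
F4 | step 10 | 2-(benzyloxy)-6-[4-(benzyloxy)-6-bromo-3-chloro-2-methoxyphenoxy]-4-methylbenzaldehyde | O=Cc1c(OCc2ccccc2)cc(C)cc1Oc1c(Br)cc(OCc2ccccc2)c(Cl)c1OC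
F5 | step 11 | 5-(benzyloxy)-2-[3-(benzyloxy)-2-carboxy-5-methylphenoxy]-4-chloro-3-methoxybenzoic acid | OC(=O)c1cc(OCc2ccccc2)c(Cl)c(OC)c1Oc1cc(C)cc(OCc2ccccc2)c1C(=O)O
F6 | step 8 | 5-methyl-1,3-phenylene bis(N,N-diethylcarbamate) | CCN(CC)C(=O)Oc1cc(C)cc(OC(=O)N(CC)CC)c1
F7 | step 8 | 5-methyl-2-(trimethylsilyl)-1,3-phenylene bis(N,N-diethylcarbamate) | CCN(CC)C(=O)Oc1cc(C)cc(OC(=O)N(CC)CC)c1[Si](C)(C)C
F8 | step 8 | 5-methyl-2-(trimethylsilyl)benzene-1,3-diol | Cc1cc(O)c([Si](C)(C)C)c(O)c1
F9 | step 6 | 1,3-bis(benzyloxy)-5-methylbenzene | Cc1cc(OCc2ccccc2)cc(OCc2ccccc2)c1
F0 | step 12 | none | none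
A1 | alternative 1 | tert-butyl 2-{[(2Z)-3-chloro-2-methoxy-4-oxopent-2-en-1-yl]oxy}-6-(methoxymethoxy)-4-methylbenzoate | CC(=O)/C(Cl)=C(\COc1cc(C)cc(OCOC)c1C(=O)OC(C)(C)C)OC
A2 | alternative 1 | dimethyl oxalate | COC(=O)C(=O)OC
A3 | alternative 1 | tert-butyl 2-[3-chloro-4-hydroxy-2-methoxy-6-(methoxycarbonyl)phenoxy]-6-(methoxymethoxy)-4-methylbenzoate | COC(=O)c1cc(O)c(Cl)c(OC)c1Oc1cc(C)cc(OCOC)c1C(=O)OC(C)(C)C
A4 | alternative 2 | methyl 5-(benzyloxy)-4-chloro-2-{[(1Z)-1-chloro-3-oxobut-1-en-1-yl]oxy}-3-methoxybenzoate (drawn as the Z isomer; the geometry is lost on ring closure) | CC(=O)/C=C(\Cl)Oc1c(C(=O)OC)cc(OCc2ccccc2)c(Cl)c1OC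
A5 | alternative 2 | benzyl 3-oxobutanoate (benzyl acetoacetate) | CC(=O)CC(=O)OCc1ccccc1
A6 | alternative 2 | benzyl 2-[4-(benzyloxy)-3-chloro-2-methoxy-6-(methoxycarbonyl)phenoxy]-6-hydroxy-4-methylbenzoate | COC(=O)c1cc(OCc2ccccc2)c(Cl)c(OC)c1Oc1cc(C)cc(O)c1C(=O)OCc1ccccc1
A7 | alternative 3 | 1-methoxy-3-methyl-1-(trimethylsilyloxy)buta-1,3-diene | COC(O[Si](C)(C)C)=CC(C)=C
A8 | alternative 3 | methyl 5-(benzyloxy)-2-[(3-tert-butoxy-3-oxoprop-1-yn-1-yl)oxy]-4-chloro-3-methoxybenzoate | COC(=O)c1cc(OCc2ccccc2)c(Cl)c(OC)c1OC#CC(=O)OC(C)(C)C
A9 | alternative 3 | tert-butyl 2-[4-(benzyloxy)-3-chloro-2-methoxy-6-(methoxycarbonyl)phenoxy]-6-hydroxy-4-methylbenzoate | COC(=O)c1cc(OCc2ccccc2)c(Cl)c(OC)c1Oc1cc(C)cc(O)c1C(=O)OC(C)(C)C
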